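Ring B (C1, C2, C3, C4, C4a, C8a) of the 2-hydroxy-3-alkyl-1,4-naphthoquinone is cut at both aryl–carbonyl bonds, C4–C4a and C1–C8a, so that the unsubstituted ring A arrives as symmetrical benzyne. In one flask benzyne inserts into the C(α)–C(ketone) bond of an acyclic β-ketoester, base closes C2–C3 by Dieckmann condensation, and air oxidises C1 to complete the hydroxyquinone. The precursor is a methyl 3-oxoheptanoate whose chain already carries the gem-dimethyl quaternary carbon and the neopentyl oxygen as a p-methoxybenzyl ether. Deprotection and esterification with the (2E,6R)-acid from (R)-linalool, the only source of chirality, finish the target.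

Key step: step 5

Remark: atom labels C1–C4, C4a and C8a are those of the naphthoquinone of the target; salts, conjugate bases and fleeting mechanistic species (tetrahedral adducts, the aryl anion and four-membered alkoxide of the insertion, peroxy and selenium adducts) are not numbered, only discrete compounds formed in the flask.

Step 1
Reactants: 1 2,2-dimethylpent-4-en-1-ol
Product: 2 1-{[(2,2-dimethylpent-4-en-1-yl)oxy]methyl}-4-methoxybenzene (p-methoxybenzyl ether of 1)
Conditions: NaH, 4-methoxybenzyl chloride, tetrabutylammonium iodide Bu4NI (cat.), DMF, 0 °C to rt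
Reagents that add atoms: 4-methoxybenzyl chloride, COc1ccc(CCl)cc1
Why: Williamson etherification in which the unhindered oxygen of the neopentyl alkoxide displaces halide from the activated benzylic carbon, so the neighbouring quaternary carbon does not slow the reaction and the terminal alkene is untouched.

Step 2
Reactants: 2 1-{[(2,2-dimethylpent-4-en-1-yl)oxy]methyl}-4-methoxybenzene
Product: 4 5-[(4-methoxybenzyl)oxy]-4,4-dimethylpentan-1-ol, via B-alkyl-9-borabicyclo[3.3.1]nonane 3 (not isolated)
Conditions: 9-borabicyclo[3.3.1]nonane (9-BBN), THF, 0 °C to rt; then NaOH, H2O2, 0 °C to rt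
Reagents that add atoms: hydrogen peroxide, OO
Why: Hydroboration–oxidation: the bulky dialkylborane adds anti-Markovnikov to the monosubstituted alkene, and alkaline peroxide replaces the terminal C–B bond by C–O while the ether stays intact.

Step 3
Reactants: 4 5-[(4-methoxybenzyl)oxy]-4,4-dimethylpentan-1-ol
Product: 6 5-[(4-methoxybenzyl)oxy]-4,4-dimethylpentanoic acid, via aldehyde 5 (not isolated)
Conditions: 2,2,6,6-tetramethylpiperidin-1-oxyl (cat.), PhI(OAc)2, MeCN/H2O, rt
Reagents that add atoms: water, O
Why: Nitroxyl/oxoammonium-catalysed oxidation with PhI(OAc)2 as terminal oxidant takes the primary alcohol through aldehyde 5 and its hydrate to the acid under near-neutral conditions that a p-methoxybenzyl ether tolerates.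

Step 4
Reactants: 6 5-[(4-methoxybenzyl)oxy]-4,4-dimethylpentanoic acid; 7 potassium methyl malonate (KO2CCH2CO2Me)
Product: 10 methyl 7-[(4-methoxybenzyl)oxy]-6,6-dimethyl-3-oxoheptanoate, via acyl imidazolide 8 (not isolated), via acylmalonic half-ester 9 (not isolated)
Conditions: 1,1'-carbonyldiimidazole, THF, rt; then 7, MgCl2, THF, rt to 50 °C; dilute aq. HCl work-up
Reagents that add atoms: none
Why: Masamune–Brooks homologation: the acid is activated as acyl imidazolide 8, the magnesium chelate of the malonate half-ester is C-acylated, and adduct 9 loses CO2 to give the β-ketoester without any reagent that would touch the ether.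

Step 5
Reactants: 10 methyl 7-[(4-methoxybenzyl)oxy]-6,6-dimethyl-3-oxoheptanoate; 11 2-(trimethylsilyl)phenyl trifluoromethanesulfonate
Product: 15 2-hydroxy-3-{3-[(4-methoxybenzyl)oxy]-2,2-dimethylpropyl}naphthalene-1,4-dione, via benzyne 12 (not isolated), via ortho-acylphenylacetate ester 13 (not isolated), via 2-alkylnaphthalene-1,3-diol 14 (not isolated)
Conditions: 11 (1.3 equiv), CsF (3 equiv), MeCN, 80 °C; then NaOMe, MeOH, air, rt; 1 M HCl work-up
Reagents that add atoms: dioxygen (from air), O=O
Why: Fluoride-induced 1,2-elimination of 11 gives benzyne 12, which the enolate of 10 attacks through its α-carbon; the resulting aryl anion adds to the neighbouring ketone to give a four-membered benzocyclobutene alkoxide, and its fragmentation to the ester-stabilised benzylic enolate leaves the arene inserted between the α-carbon and the ketone carbon, forming C1–C8a and C4–C4a in 13. The closest known reaction type is the aryne acyl-alkylation (formal sigma-bond insertion) of β-ketoesters followed in the same flask by condensation and aerobic oxidation to 3-substituted 2-hydroxy-1,4-naphthoquinones, applied here to a new side chain. Methoxide then forms the ketone enolate at the chain CH2, which attacks the methyl ester in a Dieckmann condensation forming C2–C3; this closure of ring B is 6-(enolendo)-exo-trig, since the enolate C3=C4 bond lies inside the new ring, and it is pulled forward by aromatisation to diol 14. Air oxidises the electron-rich naphtholate of 14 at its only unsubstituted ring carbon, C1, to the quinone carbonyl, and the product rests as its stable hydroxyquinone anion until acidified. No stereocentre is formed; the step needs C- over O-arylation and insertion on the ketone side, the first being normal for soft β-ketoester enolates and the second secured because the aryl anion adds to the more electrophilic ketone and cleavage then releases an ester enolate, while the symmetrical aryne leaves no regiochemical question and only one six-membered Dieckmann mode exists. The ether oxygen and the quaternary carbon of the chain are inert to fluoride, methoxide and air.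

Step 6
Reactants: 15 2-hydroxy-3-{3-[(4-methoxybenzyl)oxy]-2,2-dimethylpropyl}naphthalene-1,4-dione
Product: 16 2-hydroxy-3-(3-hydroxy-2,2-dimethylpropyl)naphthalene-1,4-dione
Conditions: 2,3-dichloro-5,6-dicyano-1,4-benzoquinone (DDQ), CH2Cl2/H2O, 0 °C to rt
Reagents that add atoms: none
Why: Oxidative deprotection: the electron-rich p-methoxybenzyl ether transfers hydride to DDQ and water hydrolyses the oxocarbenium ion, whereas the electron-poor hydroxyquinone is inert to DDQ and the weakly acidic medium is too mild to cyclise the freed alcohol onto the quinone.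

Step 7
Reactants: 17 (R)-linalool, (3R)-3,7-dimethylocta-1,6-dien-3-ol
Product: 19 (2E,6R)-6-hydroxy-2,6-dimethylocta-2,7-dienal, via allylic alcohol 18 (not isolated)
Conditions: SeO2, 1,4-dioxane/EtOH, 80 °C
Reagents that add atoms: selenium dioxide, O=[Se]=O
Why: Riley allylic oxidation (ene reaction, then [2,3]-sigmatropic shift) attacks the more substituted end of the trisubstituted alkene at its (E)-methyl group and carries the first-formed alcohol 18 on to the conjugated aldehyde, while the vinyl group has no allylic hydrogen and the (R) carbinol centre brought in with 17 is not involved.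

Step 8
Reactants: 19 (2E,6R)-6-hydroxy-2,6-dimethylocta-2,7-dienal
Product: 20 (2E,6R)-6-hydroxy-2,6-dimethylocta-2,7-dienoic acid
Conditions: NaClO2, NaH2PO4, 2-methylbut-2-ene, t-BuOH/H2O, rt
Reagents that add atoms: sodium chlorite, [Na+].[O-]Cl=O
Why: Pinnick oxidation converts the conjugated aldehyde into the acid without touching either alkene or the enoate geometry, because 2-methylbut-2-ene scavenges the hypochlorous acid released, and the remote stereocentre is unaffected.

Step 9
Reactants: 16 2-hydroxy-3-(3-hydroxy-2,2-dimethylpropyl)naphthalene-1,4-dione; 20 (2E,6R)-6-hydroxy-2,6-dimethylocta-2,7-dienoic acid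
Product: 22 Rhinacanthin H, 3-(3-hydroxy-1,4-dioxo-1,4-dihydronaphthalen-2-yl)-2,2-dimethylpropyl (2E,6R)-6-hydroxy-2,6-dimethylocta-2,7-dienoate, via mixed anhydride 21 (not isolated)
Conditions: 20, 2,4,6-trichlorobenzoyl chloride, Et3N, THF, rt; then 16, 4-(dimethylamino)pyridine, toluene, rt; dilute aq. citric acid work-up
Reagents that add atoms: none
Why: Yamaguchi esterification: the hindered aroyl group of 21 directs 4-(dimethylamino)pyridine to the enoyl carbonyl and the acylpyridinium acylates the primary neopentyl alcohol, the tertiary hydroxyl being too hindered to compete and any ester formed at the acidic C2 enol being a vinylogous anhydride that passes its acyl group on or is hydrolysed on work-up, so the (6R) centre and the (E) alkene are carried through unchanged.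

Compound list
1 | 2,2-dimethylpent-4-en-1-ol | C=CCC(C)(C)CO | starting material
2 | 1-{[(2,2-dimethylpent-4-en-1-yl)oxy]methyl}-4-methoxybenzene | C=CCC(C)(C)COCc1ccc(OC)cc1 | intermediate
3 | 9-{5-[(4-methoxybenzyl)oxy]-4,4-dimethylpentyl}-9-borabicyclo[3.3.1]nonane (not isolated) | COc1ccc(COCC(C)(C)CCCB2C3CCCC2CCC3)cc1 | intermediate
4 | 5-[(4-methoxybenzyl)oxy]-4,4-dimethylpentan-1-ol | COc1ccc(COCC(C)(C)CCCO)cc1 | intermediate
5 | 5-[(4-methoxybenzyl)oxy]-4,4-dimethylpentanal (not isolated) | COc1ccc(COCC(C)(C)CCC=O)cc1 | intermediate
6 | 5-[(4-methoxybenzyl)oxy]-4,4-dimethylpentanoic acid | COc1ccc(COCC(C)(C)CCC(=O)O)cc1 | intermediate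
7 | potassium methyl malonate (potassium 3-methoxy-3-oxopropanoate) | COC(=O)CC(=O)[O-].[K+] | starting material
8 | 1-(1H-imidazol-1-yl)-5-[(4-methoxybenzyl)oxy]-4,4-dimethylpentan-1-one (acyl imidazolide, not isolated) | COc1ccc(COCC(C)(C)CCC(=O)n2ccnc2)cc1 | intermediate
9 | 2-(methoxycarbonyl)-7-[(4-methoxybenzyl)oxy]-6,6-dimethyl-3-oxoheptanoic acid (present as its magnesium chelate, not isolated) | COC(=O)C(C(=O)O)C(=O)CCC(C)(C)COCc1ccc(OC)cc1 | intermediate
10 | methyl 7-[(4-methoxybenzyl)oxy]-6,6-dimethyl-3-oxoheptanoate | COC(=O)CC(=O)CCC(C)(C)COCc1ccc(OC)cc1 | intermediate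
11 | 2-(trimethylsilyl)phenyl trifluoromethanesulfonate | C[Si](C)(C)c1ccccc1OS(=O)(=O)C(F)(F)F | starting material
12 | benzyne (1,2-didehydrobenzene, not isolated) | C1#CC=CC=C1 | intermediate
13 | methyl 2-(2-{5-[(4-methoxybenzyl)oxy]-4,4-dimethylpentanoyl}phenyl)acetate (not isolated) | COC(=O)Cc1ccccc1C(=O)CCC(C)(C)COCc1ccc(OC)cc1 | intermediate
14 | 2-{3-[(4-methoxybenzyl)oxy]-2,2-dimethylpropyl}naphthalene-1,3-diol (not isolated) | COc1ccc(COCC(C)(C)Cc2c(O)cc3ccccc3c2O)cc1 | intermediate
15 | 2-hydroxy-3-{3-[(4-methoxybenzyl)oxy]-2,2-dimethylpropyl}naphthalene-1,4-dione | COc1ccc(COCC(C)(C)CC2=C(O)C(=O)c3ccccc3C2=O)cc1 | intermediate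
16 | 2-hydroxy-3-(3-hydroxy-2,2-dimethylpropyl)naphthalene-1,4-dione | OCC(C)(C)CC1=C(O)C(=O)c2ccccc2C1=O | intermediate
17 | (R)-linalool, (3R)-3,7-dimethylocta-1,6-dien-3-ol | C=C[C@](C)(O)CCC=C(C)C | starting material
18 | (2E,6R)-2,6-dimethylocta-2,7-diene-1,6-diol (not isolated) | C=C[C@](C)(O)CC/C=C(\C)CO | intermediate
19 | (2E,6R)-6-hydroxy-2,6-dimethylocta-2,7-dienal | C=C[C@](C)(O)CC/C=C(\C)C=O | intermediate
20 | (2E,6R)-6-hydroxy-2,6-dimethylocta-2,7-dienoic acid | C=C[C@](C)(O)CC/C=C(\C)C(=O)O | intermediate
21 | (2E,6R)-6-hydroxy-2,6-dimethylocta-2,7-dienoic 2,4,6-trichlorobenzoic anhydride (not isolated) | C=C[C@](C)(O)CC/C=C(\C)C(=O)OC(=O)c1c(Cl)cc(Cl)cc1Cl | intermediate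
22 | Rhinacanthin H, 3-(3-hydroxy-1,4-dioxo-1,4-dihydronaphthalen-2-yl)-2,2-dimethylpropyl (2E,6R)-6-hydroxy-2,6-dimethylocta-2,7-dienoate | C=C[C@](C)(O)CC/C=C(\C)C(=O)OCC(C)(C)CC1=C(O)C(=O)c2ccccc2C1=O | target

Total step count: 9.
Longest linear sequence: 7 steps (steps 1, 2, 3, 4, 5, 6 and 9, from 1). The acid 20 is made in 2 steps (7 and 8) from 17 and joins in step 9.

Steps most likely to fail

Step 5. The enolate may arylate the aryne without the ring-expanding fragmentation (plain α- or O-arylation), the aryne may be lost to oligomerisation, or the base/air stage may stall before ring closure or over-oxidise the hydroxyquinone anion. Fallback, setting out from 2: the terminal alkene would be isomerised with RuHCl(CO)(PPh3)3 (cat.) in toluene at 80 °C to 1-({[(3E)-2,2-dimethylpent-3-en-1-yl]oxy}methyl)-4-methoxybenzene F1; migration stops there because the next carbon is quaternary. Oxidative cleavage (OsO4 cat., NaIO4, 2,6-lutidine, dioxane/H2O) would give 3-[(4-methoxybenzyl)oxy]-2,2-dimethylpropanal F2. Organocatalytic three-component reductive alkylation of commercial 2-hydroxy-1,4-naphthoquinone with F2 and diethyl 2,6-dimethyl-1,4-dihydropyridine-3,5-dicarboxylate (L-proline cat., CH2Cl2, rt; Knoevenagel condensation to the quinone methide, then hydride transfer) would attach the chain at C3 and return to the route at 15.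

Step 9. Acylation at the acidic C2 enol hydroxyl may compete with the slow acylation of the hindered neopentyl alcohol by an α-branched enoyl donor, so that the activated acid is consumed unproductively. Fallback, setting out from 16: trimethylsilyldiazomethane (MeOH/toluene, 0 °C) methylates only the vinylogous acid and would give 3-(3-hydroxy-2,2-dimethylpropyl)-2-methoxynaphthalene-1,4-dione F3. Mixed-anhydride acylation of this ordinary primary alcohol with 20 would give 3-(3-methoxy-1,4-dioxo-1,4-dihydronaphthalen-2-yl)-2,2-dimethylpropyl (2E,6R)-6-hydroxy-2,6-dimethylocta-2,7-dienoate F4. Addition–elimination of hydroxide at C2 of the vinylogous methyl ester (dilute LiOH, THF/H2O, 0 °C), much faster than attack on the hindered enoate, would release methanol and return to the route at 22.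

Step 7. The oxidation may stop short or run on, giving alcohol/aldehyde mixtures and selenium-bound by-products, and the hot, mildly acidic medium may ionise or rearrange the tertiary allylic alcohol, costing material and possibly configurational purity at C6. Fallback, setting out from 17: ozonolysis limited to one equivalent (O3, CH2Cl2/MeOH, −78 °C; then Me2S) would cleave only the electron-rich trisubstituted alkene and give the hydroxy aldehyde in its closed form, (5R)-5-ethenyl-5-methyloxolan-2-ol F5. Wittig olefination of this lactol with the stabilised ylide methyl 2-(triphenylphosphoranylidene)propanoate (toluene, 80 °C) would give methyl (2E,6R)-6-hydroxy-2,6-dimethylocta-2,7-dienoate F6. Saponification (LiOH, THF/H2O, rt) would return to the route at 20, replacing steps 7 and 8.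

Further compounds
F1 | step 5 | 1-({[(3E)-2,2-dimethylpent-3-en-1-yl]oxy}methyl)-4-methoxybenzene | C/C=C/C(C)(C)COCc1ccc(OC)cc1
F2 | step 5 | 3-[(4-methoxybenzyl)oxy]-2,2-dimethylpropanal | O=CC(C)(C)COCc1ccc(OC)cc1
F3 | step 9 | 3-(3-hydroxy-2,2-dimethylpropyl)-2-methoxynaphthalene-1,4-dione | COC1=C(CC(C)(C)CO)C(=O)c2ccccc2C1=O
F4 | step 9 | 3-(3-methoxy-1,4-dioxo-1,4-dihydronaphthalen-2-yl)-2,2-dimethylpropyl (2E,6R)-6-hydroxy-2,6-dimethylocta-2,7-dienoate | C=C[C@](C)(O)CC/C=C(\C)C(=O)OCC(C)(C)CC1=C(OC)C(=O)c2ccccc2C1=O
F5 | step 7 | (5R)-5-ethenyl-5-methyloxolan-2-ol (mixture of anomers) | C=C[C@](C)(OC1O)CC1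
F6 | step 7 | methyl (2E,6R)-6-hydroxy-2,6-dimethylocta-2,7-dienoate | C=C[C@](C)(O)CC/C=C(\C)C(=O)OC
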